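**Retrosynthetic overview**
- Coumarin lactone ring (formed last): Knoevenagel condensation/lactonisation joins a citrinin-type quinone methide (a masked salicylaldehyde carrying the hydroxybutyl chain) to a (2R)-dihydropyranon-6-yl acetate.
- Dihydropyranone ring (key step): two-carbon ring expansion of (R)-β-butyrolactone by the dianion of methyl acetoacetate (acyl transfer, then cyclodehydration).
- Quinone methide: orthoformate C-formylation/cyclisation of a 5-alkyl-2,4-dimethylresorcinol at its single free ring position.
- Benzene ring (built de novo): C-acylation of the dianion of 3-methylhexane-2,4-dione by trans-3,4-dimethyl-β-lactone (from (S)-β-butyrolactone by anti-selective enolate methylation), then aldol aromatisation.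
- Order of ring formation: dihydropyranone; benzene; transient pyran of the quinone methide; coumarin pyranone.

Assumption: lithium enolates and dianions are treated as ionised forms of the numbered compounds and get no numbers of their own. The descriptors read from the SMILES are (2R,3S) for the 3-hydroxybutan-2-yl chain and (2R) for the pyranone.

**Step 1**
Reactants: 1 (4R)-4-methyloxetan-2-one [(R)-β-butyrolactone]; 2 methyl 3-oxobutanoate (methyl acetoacetate)
Product: 4 methyl 2-[(2R)-2-methyl-4-oxo-3,4-dihydro-2H-pyran-6-yl]acetate, via hydroxy diketo ester 3 (not isolated)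
Conditions: 2 (2.2 equiv), LiN(iPr)2 (4.4 equiv), THF, −78 to 0 °C; 1 (1.0 equiv), −78 °C, 1 h; aq. HCl; crude, TsOH·H2O (10 mol%), CH2Cl2, rt
Reagents that add atoms: none
Why: Proposed new method: a two-carbon ring expansion of a β-lactone (oxetan-2-one to 2,3-dihydro-4H-pyran-4-one) in which the hard γ-carbanion of the acetoacetate dianion adds to the strained acyl carbon, the tetrahedral intermediate collapses by acyl–O cleavage (the C–O bond at the stereocentre is never broken, so R is retained) to the δ-alkoxy tricarbonyl 3, and on acidification the tethered hydroxyl adds 6-exo to the C3 ketone and dehydrates to the vinylogous ester, so that C4 and C3 of the acetoacetate end up inserted into the former lactone C(=O)–O bond; the closest known reaction types are the Huckin–Weiler γ-acylation of acetoacetate dianions by esters, acyl-selective opening of β-lactones by hard nucleophiles, acid cyclodehydration of δ-hydroxy-β-diketones, and acylation-triggered ring expansions of lactams.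

**Step 2**
Reactants: 5 3-methylpentane-2,4-dione
Product: 6 3-methylhexane-2,4-dione
Conditions: LiN(iPr)2 (2.1 equiv), THF, 0 °C; MeI (1.0 equiv), −78 to 0 °C; aq. HCl
Reagents that add atoms: iodomethane (CI)
Why: Hauser–Harris dianion alkylation: the second deprotonation takes place at a terminal methyl group and this far more nucleophilic carbanion is methylated selectively by one equivalent of MeI; no stereocentre is formed.

**Step 3**
Reactants: 7 (4S)-4-methyloxetan-2-one [(S)-β-butyrolactone]
Product: 8 (3S,4S)-3,4-dimethyloxetan-2-one (trans)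
Conditions: LiN(iPr)2 (1.05 equiv), THF, −78 °C; MeI (3 equiv), −78 to −40 °C
Reagents that add atoms: iodomethane (CI)
Why: Fráter–Seebach-type alkylation of a β-lactone enolate (β-elimination is geometrically disfavoured in the four-membered ring at −78 °C): MeI approaches the planar enolate anti to the C4 methyl group, which sets C3 as S (trans, expected dr ≥ 95:5).

**Step 4**
Reactants: 6 3-methylhexane-2,4-dione; 8 (3S,4S)-3,4-dimethyloxetan-2-one
Product: 10 5-[(2R,3S)-3-hydroxybutan-2-yl]-2,4-dimethylbenzene-1,3-diol, via hydroxy triketone 9 (not isolated)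
Conditions: 6 (2.2 equiv), LiN(iPr)2 (4.4 equiv), THF, 0 °C; 8 (1.0 equiv), −78 to −20 °C; then 1 M aq. KOH, MeOH, 40 °C, N2; aq. HCl
Reagents that add atoms: none
Why: Hauser–Harris C-acylation of the diketone dianion by the strained lactone (acyl–O cleavage, both stereocentres untouched) gives triketone 9, whose ethyl-ketone CH2 closes onto C7 in a Collie–Harris aldol condensation/dehydration that is the only cyclisation mode able to aromatise, while the C8 hydrogen is shielded because the C5–C7 diketone sits as its enolate, so the (R) benzylic and (S) carbinol centres of 10 are those set in 8.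

**Step 5**
Reactants: 10 5-[(2R,3S)-3-hydroxybutan-2-yl]-2,4-dimethylbenzene-1,3-diol
Product: 12 (3S,4R)-8-hydroxy-3,4,5,7-tetramethyl-3,4-dihydro-6H-isochromen-6-one, via methoxy acetal 11 (not isolated)
Conditions: HC(OMe)3 (5 equiv), CF3CO2H–CH2Cl2 (1:4), 0 °C to rt; evaporate; H2O work-up
Reagents that add atoms: trimethyl orthoformate (COC(OC)OC)
Why: Orthoformate (Gross-type) electrophilic formylation at the only free ring position, which is ortho and para to the two hydroxyls, followed by oxa-Pictet–Spengler-type capture by the side-chain hydroxyl and loss of methanol to the citrinin-type quinone methide; no stereocentre is touched.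

**Step 6**
Reactants: 12 (3S,4R)-8-hydroxy-3,4,5,7-tetramethyl-3,4-dihydro-6H-isochromen-6-one; 4 methyl 2-[(2R)-2-methyl-4-oxo-3,4-dihydro-2H-pyran-6-yl]acetate
Product: 14 7-hydroxy-5-[(2R,3S)-3-hydroxybutan-2-yl]-6,8-dimethyl-3-[(2R)-2-methyl-4-oxo-3,4-dihydro-2H-pyran-6-yl]-2H-chromen-2-one (target), via arylidene ester 13 (not isolated)
Conditions: 4 (1.3 equiv), piperidine (20 mol%), AcOH (20 mol%), MeOH, 60 °C
Reagents that add atoms: none
Why: Knoevenagel condensation/lactonisation (the classical salicylaldehyde-to-coumarin synthesis): piperidine opens 12 at C1 to the salicylidene iminium, the doubly activated CH2 of 4 condenses there (only this carbon has the two hydrogens needed), and the ortho phenol closes irreversibly onto the ester, which drains any reversible oxa-Michael adducts, while the three stereocentres are not acidified under this weak buffer.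

**Compound list**
1 | (4R)-4-methyloxetan-2-one | C[C@@H]1CC(=O)O1 | starting material
2 | methyl 3-oxobutanoate | COC(=O)CC(C)=O | starting material
3 | methyl (7R)-7-hydroxy-3,5-dioxooctanoate | COC(=O)CC(=O)CC(=O)C[C@@H](C)O | intermediate (not isolated)
4 | methyl 2-[(2R)-2-methyl-4-oxo-3,4-dihydro-2H-pyran-6-yl]acetate | COC(=O)CC1=CC(=O)C[C@@H](C)O1 | intermediate
5 | 3-methylpentane-2,4-dione | CC(=O)C(C)C(C)=O | starting material
6 | 3-methylhexane-2,4-dione | CCC(=O)C(C)C(C)=O | intermediate
7 | (4S)-4-methyloxetan-2-one | C[C@H]1CC(=O)O1 | starting material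
8 | (3S,4S)-3,4-dimethyloxetan-2-one | O=C1[C@@H](C)[C@H](C)O1 | intermediate
9 | (8S,9S)-9-hydroxy-4,8-dimethyldecane-3,5,7-trione (C4 epimers) | CCC(=O)C(C)C(=O)CC(=O)[C@@H](C)[C@H](C)O | intermediate (not isolated)
10 | 5-[(2R,3S)-3-hydroxybutan-2-yl]-2,4-dimethylbenzene-1,3-diol | Cc1c(O)c(C)c(O)cc1[C@@H](C)[C@H](C)O | intermediate
11 | (3S,4R)-1-methoxy-3,4,5,7-tetramethyl-3,4-dihydro-1H-isochromene-6,8-diol (C1 epimers) | Cc1c(O)c(C)c(O)c2c1[C@@H](C)[C@H](C)OC2OC | intermediate (not isolated)
12 | (3S,4R)-8-hydroxy-3,4,5,7-tetramethyl-3,4-dihydro-6H-isochromen-6-one | CC1=C2[C@@H](C)[C@H](C)OC=C2C(O)=C(C)C1=O | intermediate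
13 | methyl (2Z)-3-{2,4-dihydroxy-6-[(2R,3S)-3-hydroxybutan-2-yl]-3,5-dimethylphenyl}-2-[(2R)-2-methyl-4-oxo-3,4-dihydro-2H-pyran-6-yl]prop-2-enoate | COC(=O)/C(=C\c1c(O)c(C)c(O)c(C)c1[C@@H](C)[C@H](C)O)C1=CC(=O)C[C@@H](C)O1 | intermediate (not isolated)
14 | 7-hydroxy-5-[(2R,3S)-3-hydroxybutan-2-yl]-6,8-dimethyl-3-[(2R)-2-methyl-4-oxo-3,4-dihydro-2H-pyran-6-yl]-2H-chromen-2-one | Cc1c(O)c(C)c2oc(=O)c(C3=CC(=O)C[C@@H](C)O3)cc2c1[C@@H](C)[C@H](C)O | target

**Step count and risks**
Total steps: 6. Longest linear sequence: 4 steps (5 → 6 → 10 → 12 → 14, or 7 → 8 → 10 → 12 → 14).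

Steps most likely to fail:

1. Step 1 (the proposed ring expansion). The dianion may deprotonate the lactone or open it at C4, and the tricarbonyl 3 may close to a 4-hydroxy-2-pyrone instead of the dihydropyranone. The fallback uses known chemistry, sets out from 1 (with 2) and comes back at 4. Lactone 1 is opened at the acyl carbon with MeNH(OMe)·HCl/Me2AlCl to (3R)-3-hydroxy-N-methoxy-N-methylbutanamide F1. This is silylated (tBuMe2SiCl, imidazole) to (3R)-3-[(tert-butyldimethylsilyl)oxy]-N-methoxy-N-methylbutanamide F2. The dianion of 2 is then acylated by this Weinreb amide to methyl (7R)-7-[(tert-butyldimethylsilyl)oxy]-3,5-dioxooctanoate F3. Aqueous HF in MeCN removes the silyl group and cyclodehydrates the δ-hydroxy-β-diketone to 4.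

2. Step 4 (acylation and aromatisation in one flask). The risks are lactone enolisation instead of acyl transfer, retro-aldol or dehydration of the β-hydroxy ketone in KOH, and partial epimerisation at C8 of 9 before ring closure. The fallback sets out from 8 (with 6) and comes back at 10; it replaces the one-pot lactone cascade by a protected open-chain acyl donor with an isolated triketone. Lactone 8 is opened with MeNH(OMe)·HCl/Me2AlCl to (2S,3S)-3-hydroxy-N-methoxy-N,2-dimethylbutanamide F4 and silylated to (2S,3S)-3-[(tert-butyldimethylsilyl)oxy]-N-methoxy-N,2-dimethylbutanamide F5. The dianion of 6 is acylated to (8S,9S)-9-[(tert-butyldimethylsilyl)oxy]-4,8-dimethyldecane-3,5,7-trione F6, which is isolated. F6 is cyclised under a separately tuned mild buffer (aq. K2CO3/MeOH, pH 9–10, rt) to 5-{(2R,3S)-3-[(tert-butyldimethylsilyl)oxy]butan-2-yl}-2,4-dimethylbenzene-1,3-diol F7. Bu4NF then gives 10.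

3. Step 6 (coumarin formation). The adduct at C1 of 12 may stay as a stable isochroman and not open, and piperidine may attack the vinylogous ester of 4. The fallback sets out from 4 and 10 and comes back at 14, bypassing 12, by moving the one-carbon unit onto the pyranone partner. Ester 4 is condensed with Me2NCH(OMe)2 to methyl 3-(dimethylamino)-2-[(2R)-2-methyl-4-oxo-3,4-dihydro-2H-pyran-6-yl]prop-2-enoate F8. This is heated with resorcinol 10 in AcOH (Pechmann-type condensation at the only free ring position, then lactonisation) to give 14 directly.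

**Further compounds**
F1 | step 1 | (3R)-3-hydroxy-N-methoxy-N-methylbutanamide | CON(C)C(=O)C[C@@H](C)O
F2 | step 1 | (3R)-3-[(tert-butyldimethylsilyl)oxy]-N-methoxy-N-methylbutanamide | CON(C)C(=O)C[C@@H](C)O[Si](C)(C)C(C)(C)C
F3 | step 1 | methyl (7R)-7-[(tert-butyldimethylsilyl)oxy]-3,5-dioxooctanoate | COC(=O)CC(=O)CC(=O)C[C@@H](C)O[Si](C)(C)C(C)(C)C
F4 | step 4 | (2S,3S)-3-hydroxy-N-methoxy-N,2-dimethylbutanamide | CON(C)C(=O)[C@@H](C)[C@H](C)O
F5 | step 4 | (2S,3S)-3-[(tert-butyldimethylsilyl)oxy]-N-methoxy-N,2-dimethylbutanamide | CON(C)C(=O)[C@@H](C)[C@H](C)O[Si](C)(C)C(C)(C)C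
F6 | step 4 | (8S,9S)-9-[(tert-butyldimethylsilyl)oxy]-4,8-dimethyldecane-3,5,7-trione | CCC(=O)C(C)C(=O)CC(=O)[C@@H](C)[C@H](C)O[Si](C)(C)C(C)(C)C
F7 | step 4 | 5-{(2R,3S)-3-[(tert-butyldimethylsilyl)oxy]butan-2-yl}-2,4-dimethylbenzene-1,3-diol | Cc1c(O)c(C)c(O)cc1[C@@H](C)[C@H](C)O[Si](C)(C)C(C)(C)C
F8 | step 6 | methyl 3-(dimethylamino)-2-[(2R)-2-methyl-4-oxo-3,4-dihydro-2H-pyran-6-yl]prop-2-enoate (E/Z mixture) | COC(=O)C(=CN(C)C)C1=CC(=O)C[C@@H](C)O1
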